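At 20.0 min the midnight flask reads substrate 4.6% and product 35.1%, so a leftover of 60.3% of the charge stands in neither column.

the same everywhere: gas 200 mM (held)
- midnight: substrate 2.8 M; temperature 114 °C; run made earlier
- summer: substrate 2.8 M; temperature 122 °C; run made earlier
- blue: substrate 2.0 M; temperature 125 °C; time 20 min
- grey: substrate 2.0 M; temperature 110 °C; time 20 min
- green: substrate 2.0 M; at 125 °C until 4.0 min, from then on at 110 °C; time 20 min

| run | time / min | product / % | substrate / % |
|---|---|---|---|
| midnight | 1.50 | 0.2 | 93.0 |
| midnight | 3.00 | 0.8 | 85.5 |
| midnight | 5.00 | 4.2 | 74.5 |
| midnight | 10.0 | 12.0 | 49.7 |
| midnight | 20.0 | 35.1 | 4.6 |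
| summer | 1.00 | 0.9 | 94.6 |
| summer | 2.00 | 1.1 | 89.6 |
| summer | 3.00 | 2.8 | 84.7 |
| summer | 6.00 | 8.7 | 69.6 |
| summer | 12.0 | 24.9 | 39.8 |

(each reading ± 0.5 percentage points)

- the numbers in the tables scatter by 0.5 percentage points (one standard deviation)
- at the start none of the gas is in solution

1. the best flask by amount of product, in percent of the substrate charged; "all alike" if 1.5 percentage points covers them all (blue / grey / green / all alike)
2. amount of product at the end, in percent of the substrate charged, blue
3. amount of product at the end, in percent of the substrate charged, grey
4. amount of product at the end, in percent of the substrate charged, green

Two people quarrel over that leftover. The first made the forecast and holds: “Product shows a lag, so an intermediate forms first”, and counts as intermediate whatever stands in neither column. On that view the leftover is still on its way to product, and the forecast gives 78% for blue, 36% for grey and 38.5% for green, with blue best.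

The second says part of the leftover is already dead, and reckons with the fraction still alive. Take the summer flask, closer to blue in temperature than midnight. Product's rate over the mean leftover gives 0.115 /min between 3.00 min and 6.00 min, then a lower 0.0947 /min up to 12.0 min. A true constant does not fall, but with this scatter the fall is a weak sign.

Suppose the dead part grows in a fixed ratio to product. The live fraction of the leftover is then one minus that ratio times product over leftover. Product over leftover rose from 0.336 to 0.589, so the two values read above give a ratio of 0.564. That makes the exit share, or selectivity, the part of what leaves the live intermediate that becomes product, 63.9%, a rough reading. Taken as fixed with temperature, it is a ceiling on product, and the forecast's blue stands above it. The second concedes the flasks whose forecast stands below that ceiling, grey and green, to the first view.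

Blue gives 54.5%, best of the flasks, and below both the forecast and the ceiling. Grey at 36.6% and green at 37.9% stand close to the forecast, with intermediate still 35.2% and 32.6%. Blue ends with decomposed reagent 43.4%. The share, applied to what has left substrate and intermediate in blue, gives 62.6%, so this reading runs 8.1 percentage points high.

    substrate + partner → intermediate (k = 7.10 /M/min, Ea = 84.0 kJ/mol)
    gas ⇌ partner, rate k2*(csat - [partner]) (kL = 0.740 /min)
    intermediate → product (k = 0.0520 /min, Ea = 121 kJ/mol)
    intermediate → decomposed reagent (k = 0.0400 /min, Ea = 124 kJ/mol)
    (constants at 110 °C)

Blue's charge run at 100 °C holds substrate 1.85% and intermediate 67.7% at 20.0 min, so the share gives 19.5%. The computed product there is 17.4%.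

(The earlier runs and the new flask were generated by integration with made-up constants, and the scatter is random.)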